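**Plan**

- Numbering: acid carbons are counted from the carboxyl carbon C1; the 1,2-dioxolane is O–O–C3–C4–C5 and the chain is C6–C20.
- Retrosynthesis cuts C14=C15 (Julia–Kocienski), then C12=C13 (cross-metathesis), then the ring bonds C3–C4 and C5–O; C1 is carried as a silyl-protected CH2OH and oxidised last.
- Enabling feature: C3 with its O–O unit is a ketone-level carbon (a silylperoxy ketal, the three-atom C3–O–O component), and C4–C5 is the CH2=C(CH3)– end of a 2-methyl-1-alkene (the two-carbon component) that carries the chain.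
- Forward: peroxy ketal 5 and diene 8 are joined in a (3+2) annulation that closes the only ring first; the spare vinyl group is then extended to the enal and to the triene, and C1 is finally taken to the acid.
- Stereochemistry: C3 comes from face selection at a peroxycarbenium ion held by a chiral imidodiphosphorimidate anion, and C5 from trans-selective ring closure in the same ion pair. 12E comes from cross-metathesis, 14E from the Julia–Kocienski step, and 17Z from (3Z)-hex-3-en-1-ol.

Key step: step 5

Remark: the sense of induction of the chiral anion on a peroxycarbenium ion cannot be predicted, so both catalyst antipodes would be screened and the route is written for the one that gives (3S,5S)-11; 2-methylallylmagnesium chloride is taken as the commercial THF solution.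

**Route**

Step 1
Reactants: 1 3-methylbut-3-en-1-ol
Product: 2 tert-butyl[(3-methylbut-3-en-1-yl)oxy]diphenylsilane
Conditions: TBDPSCl, imidazole, CH2Cl2, 0 °C → rt
Reagents that add atoms: tert-butyl(chloro)diphenylsilane, CC(C)(C)[Si](Cl)(c1ccccc1)c1ccccc1
Why: Imidazole-promoted silylation of a primary alcohol is routine, and a silyl ether is chosen for C1–O because it offers no carbonyl oxygen that could bind silylium or participate at the C3 cation in step 5.

Step 2
Reactants: 2 tert-butyl[(3-methylbut-3-en-1-yl)oxy]diphenylsilane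
Product: 4 tert-butyl[(3-hydroperoxy-3-methoxybutyl)oxy]diphenylsilane (racemic), via carbonyl oxide 3 (not isolated)
Conditions: O3, CH2Cl2/MeOH (4:1), −78 °C; N2 purge, warm to rt, no reductant
Reagents that add atoms: ozone, [O-][O+]=O; methanol, CO
Why: Criegee ozonolysis of a 2-methyl-1-alkene fragments to formaldehyde and the ketone O-oxide 3, which methanol traps as the α-methoxy hydroperoxide.

Step 3
Reactants: 4 tert-butyl[(3-hydroperoxy-3-methoxybutyl)oxy]diphenylsilane
Product: 5 tert-butyl({3-methoxy-3-[(triethylsilyl)peroxy]butyl}oxy)diphenylsilane (racemic)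
Conditions: Et3SiCl, imidazole, 4-(dimethylamino)pyridine (cat.), CH2Cl2, 0 °C; chromatography on Et3N-deactivated silica
Reagents that add atoms: chlorotriethylsilane, CC[Si](Cl)(CC)CC
Why: O-silylation of a hydroperoxide with a silyl chloride and imidazole is standard and installs the silyl group that the annulation later hands to the catalyst.

Step 4
Reactants: 6 7-bromohept-1-ene; 7 2-methylallylmagnesium chloride (0.5 M in THF)
Product: 8 2-methyldeca-1,9-diene
Conditions: Li2CuCl4 (3 mol%), THF, −20 → 0 °C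
Reagents that add atoms: none
Why: Kochi-type Li2CuCl4-catalysed cross-coupling of an allylic Grignard reagent with a primary alkyl bromide, in which the two termini of the methallyl unit are equivalent so only one product can form and the vinyl group is inert.

Step 5
Reactants: 5 tert-butyl({3-methoxy-3-[(triethylsilyl)peroxy]butyl}oxy)diphenylsilane; 8 2-methyldeca-1,9-diene
Product: 11 tert-butyl{2-[(3S,5S)-3,5-dimethyl-5-(oct-7-en-1-yl)-1,2-dioxolan-3-yl]ethoxy}diphenylsilane, via peroxycarbenium ion 9 (not isolated), via tertiary carbocation 10 (not isolated)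
Conditions: imidodiphosphorimidate acid (3,3'-Ar2-BINOL)P(=NTf)–N=P(NHTf)(3,3'-Ar2-BINOL), Ar = 3,5-(CF3)2C6H3 (5 mol%, pre-silylated with allyltrimethylsilane, 10 mol%), 8 (1.5 equiv), toluene/CH2Cl2, −78 °C
Reagents that add atoms: none
Why: Proposed new method: the silylated imidodiphosphorimidate transfers R3Si+ to the methoxy oxygen of 5 and expels it as a methoxysilane, leaving peroxycarbenium ion 9 paired with the chiral anion; the CH2 terminus of the 1,1-disubstituted alkene of 8 adds to C3 (C3–C4 bond) to give tertiary cation 10, whose silylated peroxy oxygen closes onto C5 (C5–O bond) and returns Et3Si+ to the anion, so the triethylsilyl group of each substrate molecule carries the chain. The closest known reaction type is the SnCl4-promoted racemic annulation of silylperoxy ketals with alkenes through peroxycarbenium ions, taken together with silylium imidodiphosphorimidate ion-pair catalysis of additions to oxocarbenium ions; pairing a peroxycarbenium ion with a chiral anion is the new element. The 1,2-dioxolane closes by oxygen capture of the C5 cation in a five-membered transition state, the second stage of a stepwise cationic (3+2) annulation (formally 5-endo with respect to the former alkene). C3 is set in the C–C bond-forming stage, where the confined anion must leave one face of the planar cation open and tell methyl from the silyloxyethyl arm, as such anions do for methyl against primary alkyl on ketone-derived cations; C5 is set in the closure, where the envelope with the octenyl chain trans to the arm is intrinsically favoured and should be reinforced inside the pocket, the cis isomer being removed by chromatography. The step needs chemoselectivity for the 1,1-disubstituted over the monosubstituted alkene of 8 and Markovnikov regiochemistry, both secured by the tertiary against secondary cation, which separates the two alkenes by orders of magnitude in nucleophilicity. Both partners carry only silyl ether oxygen, so no carbonyl group sequesters the silylium or participates at C3.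

Step 6
Reactants: 11 tert-butyl{2-[(3S,5S)-3,5-dimethyl-5-(oct-7-en-1-yl)-1,2-dioxolan-3-yl]ethoxy}diphenylsilane; 12 (E)-but-2-enal (5 equiv)
Product: 13 (2E)-9-[(3S,5S)-5-{2-[(tert-butyldiphenylsilyl)oxy]ethyl}-3,5-dimethyl-1,2-dioxolan-3-yl]non-2-enal
Conditions: second-generation Hoveyda–Grubbs catalyst RuCl2(H2IMes)(=CH-C6H4-2-OiPr) (5 mol%), CH2Cl2, 40 °C
Reagents that add atoms: none
Why: Olefin cross-metathesis of a monosubstituted alkene with crotonaldehyde gives the conjugated (E)-enal under thermodynamic control with loss of propene, and a fully alkylated dialkyl peroxide without α-hydrogen is expected to be inert to the ruthenium alkylidene.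

Step 7
Reactants: 14 (3Z)-hex-3-en-1-ol
Product: 15 5-{[(3Z)-hex-3-en-1-yl]sulfanyl}-1-phenyl-1H-tetrazole
Conditions: 1-phenyl-1H-tetrazole-5-thiol, PPh3, DIAD, THF, 0 °C → rt
Reagents that add atoms: 1-phenyl-1H-tetrazole-5-thiol, Sc1nnnn1-c1ccccc1
Why: Mitsunobu thioetherification of a primary alcohol with the acidic tetrazolethiol proceeds by SN2 displacement and leaves the (Z)-alkene untouched.

Step 8
Reactants: 15 5-{[(3Z)-hex-3-en-1-yl]sulfanyl}-1-phenyl-1H-tetrazole
Product: 16 5-{[(3Z)-hex-3-en-1-yl]sulfonyl}-1-phenyl-1H-tetrazole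
Conditions: (NH4)6Mo7O24·4H2O (10 mol%), 30% aq. H2O2, EtOH, 0 °C → rt
Reagents that add atoms: hydrogen peroxide, OO
Why: Molybdate-catalysed peroxide oxidation takes the sulfide to the sulfone chemoselectively, because sulfur is far more nucleophilic toward the peroxomolybdate than an isolated disubstituted alkene.

Step 9
Reactants: 13 (2E)-9-[(3S,5S)-5-{2-[(tert-butyldiphenylsilyl)oxy]ethyl}-3,5-dimethyl-1,2-dioxolan-3-yl]non-2-enal; 16 5-{[(3Z)-hex-3-en-1-yl]sulfonyl}-1-phenyl-1H-tetrazole
Product: 17 tert-butyl(2-{(3S,5S)-3,5-dimethyl-5-[(7E,9E,12Z)-pentadeca-7,9,12-trien-1-yl]-1,2-dioxolan-3-yl}ethoxy)diphenylsilane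
Conditions: 16 (1.2 equiv), KN(SiMe3)2, DME, −60 °C; then 13, −60 °C → rt
Reagents that add atoms: none
Why: Julia–Kocienski olefination of a non-stabilised alkyl phenyltetrazolyl sulfone anion with an enal gives the (E)-alkene at C14=C15 through the kinetically favoured anti adduct, Smiles rearrangement and anti elimination, and the dioxolane has no α-hydrogen for base-induced fragmentation.

Step 10
Reactants: 17 tert-butyl(2-{(3S,5S)-3,5-dimethyl-5-[(7E,9E,12Z)-pentadeca-7,9,12-trien-1-yl]-1,2-dioxolan-3-yl}ethoxy)diphenylsilane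
Product: 18 2-{(3S,5S)-3,5-dimethyl-5-[(7E,9E,12Z)-pentadeca-7,9,12-trien-1-yl]-1,2-dioxolan-3-yl}ethan-1-ol
Conditions: Bu4NF, THF, 0 °C → rt
Reagents that add atoms: none
Why: Fluoride-mediated cleavage of the primary silyl ether is driven by the Si–F bond and touches neither the triene nor the hindered peroxide.

Step 11
Reactants: 18 2-{(3S,5S)-3,5-dimethyl-5-[(7E,9E,12Z)-pentadeca-7,9,12-trien-1-yl]-1,2-dioxolan-3-yl}ethan-1-ol
Product: 19 2-{(3R,5S)-3,5-dimethyl-5-[(7E,9E,12Z)-pentadeca-7,9,12-trien-1-yl]-1,2-dioxolan-3-yl}acetaldehyde (used crude)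
Conditions: Dess–Martin periodinane, CH2Cl2, 0 °C → rt
Reagents that add atoms: none
Why: Dess–Martin oxidation stops at the aldehyde under non-basic conditions that avoid β-elimination of the peroxide and leave the triene alone (the descriptor at C3 changes only through ligand priority).

Step 12
Reactants: 19 2-{(3R,5S)-3,5-dimethyl-5-[(7E,9E,12Z)-pentadeca-7,9,12-trien-1-yl]-1,2-dioxolan-3-yl}acetaldehyde
Product: 20 2-{(3R,5S)-3,5-dimethyl-5-[(7E,9E,12Z)-pentadeca-7,9,12-trien-1-yl]-1,2-dioxolan-3-yl}acetic acid (CNP0215994.1)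
Conditions: NaClO2, NaH2PO4, 2-methylbut-2-ene (excess), t-BuOH/H2O, 0 °C → rt
Reagents that add atoms: sodium chlorite, [Na+].[O-]Cl=O
Why: Pinnick oxidation with buffered chlorous acid converts the aldehyde to the acid, with 2-methylbut-2-ene in large excess scavenging hypochlorous acid before it can add to the triene.

**Compound list**

1 | 3-methylbut-3-en-1-ol | C=C(C)CCO | starting material
2 | tert-butyl[(3-methylbut-3-en-1-yl)oxy]diphenylsilane | C=C(C)CCO[Si](c1ccccc1)(c1ccccc1)C(C)(C)C | intermediate
3 | carbonyl oxide, 4-[(tert-butyldiphenylsilyl)oxy]butan-2-one O-oxide | CC(CCO[Si](c1ccccc1)(c1ccccc1)C(C)(C)C)=[O+][O-] | intermediate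
4 | tert-butyl[(3-hydroperoxy-3-methoxybutyl)oxy]diphenylsilane (racemic) | COC(C)(CCO[Si](c1ccccc1)(c1ccccc1)C(C)(C)C)OO | intermediate
5 | tert-butyl({3-methoxy-3-[(triethylsilyl)peroxy]butyl}oxy)diphenylsilane (racemic) | CC[Si](CC)(CC)OOC(C)(OC)CCO[Si](c1ccccc1)(c1ccccc1)C(C)(C)C | intermediate
6 | 7-bromohept-1-ene | C=CCCCCCBr | starting material
7 | 2-methylallylmagnesium chloride | C=C(C)C[Mg]Cl | starting material
8 | 2-methyldeca-1,9-diene | C=C(C)CCCCCCC=C | intermediate
9 | peroxycarbenium ion, {4-[(tert-butyldiphenylsilyl)oxy]butan-2-ylidene}[(triethylsilyl)oxy]oxonium, paired with the imidodiphosphorimidate anion | CC(CCO[Si](c1ccccc1)(c1ccccc1)C(C)(C)C)=[O+]O[Si](CC)(CC)CC | intermediate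
10 | tertiary C5 carbocation after C3–C4 bond formation, silylperoxy group still on C3, C3 configured as in 11 | C=CCCCCCC[C+](C)C[C@](C)(CCO[Si](c1ccccc1)(c1ccccc1)C(C)(C)C)OO[Si](CC)(CC)CC | intermediate
11 | tert-butyl{2-[(3S,5S)-3,5-dimethyl-5-(oct-7-en-1-yl)-1,2-dioxolan-3-yl]ethoxy}diphenylsilane | C=CCCCCCC[C@@]1(C)C[C@](C)(CCO[Si](c2ccccc2)(c2ccccc2)C(C)(C)C)OO1 | intermediate
12 | (E)-but-2-enal | C/C=C/C=O | starting material
13 | (2E)-9-[(3S,5S)-5-{2-[(tert-butyldiphenylsilyl)oxy]ethyl}-3,5-dimethyl-1,2-dioxolan-3-yl]non-2-enal | O=C/C=C/CCCCCC[C@@]1(C)C[C@](C)(CCO[Si](c2ccccc2)(c2ccccc2)C(C)(C)C)OO1 | intermediate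
14 | (3Z)-hex-3-en-1-ol | CC/C=C\CCO | starting material
15 | 5-{[(3Z)-hex-3-en-1-yl]sulfanyl}-1-phenyl-1H-tetrazole | CC/C=C\CCSc1nnnn1-c1ccccc1 | intermediate
16 | 5-{[(3Z)-hex-3-en-1-yl]sulfonyl}-1-phenyl-1H-tetrazole | CC/C=C\CCS(=O)(=O)c1nnnn1-c1ccccc1 | intermediate
17 | tert-butyl(2-{(3S,5S)-3,5-dimethyl-5-[(7E,9E,12Z)-pentadeca-7,9,12-trien-1-yl]-1,2-dioxolan-3-yl}ethoxy)diphenylsilane | CC/C=C\C/C=C/C=C/CCCCCC[C@@]1(C)C[C@](C)(CCO[Si](c2ccccc2)(c2ccccc2)C(C)(C)C)OO1 | intermediate
18 | 2-{(3S,5S)-3,5-dimethyl-5-[(7E,9E,12Z)-pentadeca-7,9,12-trien-1-yl]-1,2-dioxolan-3-yl}ethan-1-ol | CC/C=C\C/C=C/C=C/CCCCCC[C@@]1(C)C[C@](C)(CCO)OO1 | intermediate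
19 | 2-{(3R,5S)-3,5-dimethyl-5-[(7E,9E,12Z)-pentadeca-7,9,12-trien-1-yl]-1,2-dioxolan-3-yl}acetaldehyde | CC/C=C\C/C=C/C=C/CCCCCC[C@@]1(C)C[C@](C)(CC=O)OO1 | intermediate
20 | 2-{(3R,5S)-3,5-dimethyl-5-[(7E,9E,12Z)-pentadeca-7,9,12-trien-1-yl]-1,2-dioxolan-3-yl}acetic acid (CNP0215994.1) | CC/C=C\C/C=C/C=C/CCCCCC[C@@]1(C)C[C@](C)(CC(=O)O)OO1 | target

**Count and risks**

Total: 12 steps. Longest linear sequence: 9 steps (1, 2, 3, 5, 6, 9, 10, 11, 12).

Step 5 (proposed new method). The anion may fail to discriminate the faces of the C3 cation, since both geometric isomers of the C=O+ bond are present and methyl differs little from CH2. Ring closure may also show little trans preference, or the silylium may be held by the methoxysilane by-product so that turnover stalls. The fallback uses known chemistry, sets out from 5 and 8 and gives up asymmetric induction. The two partners are combined under the established stoichiometric Lewis-acid protocol (SnCl4, CH2Cl2, −78 °C), which delivers racemic material. Chromatography on silica removes the cis diastereomer tert-butyl{2-[(3R,5S)-3,5-dimethyl-5-(oct-7-en-1-yl)-1,2-dioxolan-3-yl]ethoxy}diphenylsilane F2 (racemic). The trans racemate is then resolved by preparative HPLC on a cellulose carbamate chiral stationary phase, which separates 11 from its antipode tert-butyl{2-[(3R,5R)-3,5-dimethyl-5-(oct-7-en-1-yl)-1,2-dioxolan-3-yl]ethoxy}diphenylsilane F1. The route is rejoined at 11.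

Step 9. E-selectivity at C14=C15 may erode, the sulfonyl carbanion may deprotonate the enal at its γ-position instead of adding, or the homoallylic sulfone anion may eliminate sulfinate. The fallback sets out from 11 (with 14 for the small fragment) and forms the C13–C14 single bond by a stereospecific Suzuki coupling.
- Cross-metathesis of 11 with vinylboronic acid pinacol ester (second-generation Hoveyda–Grubbs catalyst, CH2Cl2, 40 °C) should give the (E)-alkenylboronate tert-butyl(2-{(3S,5S)-3,5-dimethyl-5-[(7E)-8-(4,4,5,5-tetramethyl-1,3,2-dioxaborolan-2-yl)oct-7-en-1-yl]-1,2-dioxolan-3-yl}ethoxy)diphenylsilane F3.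
- Separately, 14 is oxidised with Dess–Martin periodinane to (3Z)-hex-3-enal F4, which is used at once in a Takai olefination (CrCl2, CHI3, THF, 0 °C) to give (1E,4Z)-1-iodohepta-1,4-diene F5. Divalent chromium is acceptable here because this fragment carries no peroxide.
- Coupling of F3 with F5 (Pd(PPh3)4, TlOEt, THF/H2O, rt) transfers both alkene geometries and rejoins the route at 17.

Step 12. The β-peroxy aldehyde may lose the peroxide by β-elimination with ring opening before it is oxidised, and hypochlorous acid that escapes the scavenger may add to the conjugated diene. The fallback sets out from 11 and installs the carboxyl group before the triene exists.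
- Desilylation of 11 (Bu4NF, THF) gives 2-[(3S,5S)-3,5-dimethyl-5-(oct-7-en-1-yl)-1,2-dioxolan-3-yl]ethan-1-ol F6.
- Oxidation with catalytic 2,2,6,6-tetramethylpiperidin-1-oxyl and PhI(OAc)2 in aqueous MeCN, where the only alkene is an unreactive vinyl group, gives 2-[(3R,5S)-3,5-dimethyl-5-(oct-7-en-1-yl)-1,2-dioxolan-3-yl]acetic acid F7.
- Me3SiCHN2 in toluene/MeOH gives methyl 2-[(3R,5S)-3,5-dimethyl-5-(oct-7-en-1-yl)-1,2-dioxolan-3-yl]acetate F8.
- Cross-metathesis with 12 as in step 6 gives methyl 2-{(3R,5S)-3,5-dimethyl-5-[(7E)-9-oxonon-7-en-1-yl]-1,2-dioxolan-3-yl}acetate F9.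
- Julia–Kocienski olefination with 16 as in step 9 gives methyl 2-{(3R,5S)-3,5-dimethyl-5-[(7E,9E,12Z)-pentadeca-7,9,12-trien-1-yl]-1,2-dioxolan-3-yl}acetate F10.
- LiOH in aqueous THF then liberates the acid, so the route comes back at 20.

**Further compounds**

F1 | step 5 | tert-butyl{2-[(3R,5R)-3,5-dimethyl-5-(oct-7-en-1-yl)-1,2-dioxolan-3-yl]ethoxy}diphenylsilane | C=CCCCCCC[C@]1(C)C[C@@](C)(CCO[Si](c2ccccc2)(c2ccccc2)C(C)(C)C)OO1
F2 | step 5 | tert-butyl{2-[(3R,5S)-3,5-dimethyl-5-(oct-7-en-1-yl)-1,2-dioxolan-3-yl]ethoxy}diphenylsilane (racemic cis isomer, one enantiomer drawn) | C=CCCCCCC[C@@]1(C)C[C@@](C)(CCO[Si](c2ccccc2)(c2ccccc2)C(C)(C)C)OO1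
F3 | step 9 | tert-butyl(2-{(3S,5S)-3,5-dimethyl-5-[(7E)-8-(4,4,5,5-tetramethyl-1,3,2-dioxaborolan-2-yl)oct-7-en-1-yl]-1,2-dioxolan-3-yl}ethoxy)diphenylsilane | CC1(C)OB(/C=C/CCCCCC[C@@]2(C)C[C@](C)(CCO[Si](c3ccccc3)(c3ccccc3)C(C)(C)C)OO2)OC1(C)C
F4 | step 9 | (3Z)-hex-3-enal | CC/C=C\CC=O
F5 | step 9 | (1E,4Z)-1-iodohepta-1,4-diene | CC/C=C\C/C=C/I
F6 | step 12 | 2-[(3S,5S)-3,5-dimethyl-5-(oct-7-en-1-yl)-1,2-dioxolan-3-yl]ethan-1-ol | C=CCCCCCC[C@@]1(C)C[C@](C)(CCO)OO1
F7 | step 12 | 2-[(3R,5S)-3,5-dimethyl-5-(oct-7-en-1-yl)-1,2-dioxolan-3-yl]acetic acid | C=CCCCCCC[C@@]1(C)C[C@](C)(CC(=O)O)OO1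
F8 | step 12 | methyl 2-[(3R,5S)-3,5-dimethyl-5-(oct-7-en-1-yl)-1,2-dioxolan-3-yl]acetate | C=CCCCCCC[C@@]1(C)C[C@](C)(CC(=O)OC)OO1
F9 | step 12 | methyl 2-{(3R,5S)-3,5-dimethyl-5-[(7E)-9-oxonon-7-en-1-yl]-1,2-dioxolan-3-yl}acetate | O=C/C=C/CCCCCC[C@@]1(C)C[C@](C)(CC(=O)OC)OO1
F10 | step 12 | methyl 2-{(3R,5S)-3,5-dimethyl-5-[(7E,9E,12Z)-pentadeca-7,9,12-trien-1-yl]-1,2-dioxolan-3-yl}acetate | CC/C=C\C/C=C/C=C/CCCCCC[C@@]1(C)C[C@](C)(CC(=O)OC)OO1
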